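**Retrosynthetic overview**
1. Both 4-bromobutenolides are opened last, each to a tertiary propargylic alcohol plus CO and bromide (C–Br, C–C(=O) and acyl–O bonds). The two lactone rings are closed last, together, on the finished cyclobutane.
2. The trans-dibromide goes back to a cyclobutene. Br2 is added while the quaternary carbons still carry slim alkynyl and OSiMe3 groups, so each bromine should end anti to its vicinal C–O bond.
3. The trans-1,2-dialkynyl diol is cut at the bond to the (R)-3-hydroxyhexynyl group: alkoxide-directed acetylide addition to a 4-alkynyl-4-hydroxycyclobutenone.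
4. The four-membered ring, formed first, comes from an enantioselective α-ketol ring expansion (1,2-shift of a cyclopropane C–C bond) of a 1-alkynoylcyclopropanol, made from methyl 1-hydroxycyclopropane-1-carboxylate and hex-1-yne.

Assumption: (3R)-hex-1-yn-3-ol is bought as the single enantiomer.

**Route**

Step 1
Reactants: 1 methyl 1-hydroxycyclopropane-1-carboxylate; 2 hex-1-yne
Product: 5 1-(1-hydroxycyclopropyl)hept-2-yn-1-one, via hex-1-ynylmagnesium chloride 3 (not isolated), via Weinreb amide 4 (not isolated)
Conditions: MeNH(OMe)·HCl, i-PrMgCl, THF, −20 °C; then 3 (from 2 and i-PrMgCl, THF, 0 °C), −20 → 0 °C; pH 7 buffer, 0 °C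
Reagents that add atoms: none
Why: One-pot Weinreb ketone synthesis: the chloromagnesium amide turns the ester into the N-methoxy-N-methylamide and the alkynyl Grignard reagent adds only once because the chelated tetrahedral adduct survives until the buffered quench, which also keeps the base-sensitive hydroxy ynone from cyclising; no stereocentre is formed.

Step 2
Reactants: 5 1-(1-hydroxycyclopropyl)hept-2-yn-1-one
Product: 6 (2S)-2-(hex-1-yn-1-yl)-2-hydroxycyclobutan-1-one
Conditions: Sc(OTf)3 (10 mol %), i-Pr-pybox (12 mol %, the enantiomer that gives (2S)-6), 4 Å MS, CH2Cl2, −20 °C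
Reagents that add atoms: none
Why: Proposed new method: ring-expanding α-ketol (acyloin) rearrangement made enantioselective – the Sc(OTf)3/pybox Lewis acid chelates the hydroxyl and the ynone carbonyl, the two enantiotopic cyclopropane C–C bonds then lie on opposite sides of the chelate plane and only the one on the open side undergoes the 1,2-shift to the carbonyl carbon, which builds the four-membered ring and the quaternary (S)-carbinol centre (the first run shows which ligand antipode gives this sense); closest known reaction types are the thermal or achiral-Lewis-acid α-ketol ring expansion of 1-acylcycloalkanols and chiral-Lewis-acid α-ketol rearrangements of chelating α-hydroxy carbonyl compounds.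

Step 3
Reactants: 6 (2S)-2-(hex-1-yn-1-yl)-2-hydroxycyclobutan-1-one
Product: 7 (4S)-4-(hex-1-yn-1-yl)-4-hydroxycyclobut-2-en-1-one
Conditions: 2-iodoxybenzoic acid (IBX), 4-methoxypyridine N-oxide, DMSO, 25 °C
Reagents that add atoms: none
Why: IBX dehydrogenation of a ketone through its enol (only C4 can enolise) gives the cyclobutenone at room temperature without base, so the quaternary carbinol centre and the alkyne stay untouched.

Step 4
Reactants: 7 (4S)-4-(hex-1-yn-1-yl)-4-hydroxycyclobut-2-en-1-one; 8 (3R)-hex-1-yn-3-ol
Product: 11 (3S,4S)-3-(hex-1-yn-1-yl)-3,4-bis(trimethylsilyloxy)-4-[(3R)-3-(trimethylsilyloxy)hex-1-yn-1-yl]cyclobut-1-ene, via dimagnesium alkynide-alkoxide 9 (not isolated), via triol tris(bromomagnesium) alkoxide 10 (not isolated)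
Conditions: 8 (2 equiv), EtMgBr (4 equiv), THF, 0 → 25 °C; then 7, −78 → −40 °C; then TMSOTf, −78 → −20 °C; cold work-up, used at once
Reagents that add atoms: trimethylsilyl trifluoromethanesulfonate, C[Si](C)(C)OS(=O)(=O)C(F)(F)F
Why: Chelation-controlled (Cram-chelate) 1,2-addition of an alkynyl Grignard reagent: the magnesium alkoxide of 7 binds the reagent on the face of its oxygen, the alkynyl group is delivered anti to the hexynyl group and the trans-diol (new centre S) results, the (R)-carbinol of 8 is carried through unchanged, and silylation in the same flask before warming forestalls alkoxide-accelerated opening of the cyclobutene.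

Step 5
Reactants: 11 (3S,4S)-3-(hex-1-yn-1-yl)-3,4-bis(trimethylsilyloxy)-4-[(3R)-3-(trimethylsilyloxy)hex-1-yn-1-yl]cyclobut-1-ene
Product: 13 (1S,2S,3R,4R)-3,4-dibromo-1-(hex-1-yn-1-yl)-2-[(3R)-3-hydroxyhex-1-yn-1-yl]cyclobutane-1,2-diol, via tris-silyl dibromide 12 (not isolated)
Conditions: Br2 (1.05 equiv), CH2Cl2, −78 °C, dark; then MeOH, AcCl (cat.), 0 °C
Reagents that add atoms: bromine, BrBr
Why: Electrophilic anti-bromination of the strained cis-alkene (the oxygen-flanked internal alkynes are far slower): bromide opens the bromonium ion at the carbon whose quaternary neighbour presents its rod-like alkynyl group and not its OSiMe3 group to the incoming nucleophile, so each C–Br bond ends anti to the vicinal C–O bond (3R,4R) and trans to the other bromine, and mild acidic methanolysis then frees the three hydroxyls without base.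

Step 6
Reactants: 13 (1S,2S,3R,4R)-3,4-dibromo-1-(hex-1-yn-1-yl)-2-[(3R)-3-hydroxyhex-1-yn-1-yl]cyclobutane-1,2-diol
Product: 14 (3R)-1-[(1S,2S,3R,4R)-3,4-dibromo-2-(hex-1-yn-1-yl)-1,2-dihydroxycyclobutyl]hex-1-yn-3-yl acetate
Conditions: Ac2O (1.2 equiv), pyridine, DMAP (5 mol %), CH2Cl2, 0 °C
Reagents that add atoms: acetic anhydride, CC(=O)OC(C)=O
Why: DMAP-catalysed acylation is selective for the secondary alcohol because both tertiary propargylic alcohols sit on fully substituted ring carbons; no stereocentre is touched.

Step 7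
Reactants: 14 (3R)-1-[(1S,2S,3R,4R)-3,4-dibromo-2-(hex-1-yn-1-yl)-1,2-dihydroxycyclobutyl]hex-1-yn-3-yl acetate
Product: 15 (1R)-1-[(5S,6S,11R,12R)-4,10,11,12-tetrabromo-3-butyl-2,8-dioxo-1,7-dioxadispiro[4.0.4.2]dodeca-3,9-dien-9-yl]butyl acetate
Conditions: PdBr2 (10 mol %), LiBr (6 equiv), 1,4-benzoquinone (2.5 equiv), AcOH (4 equiv), CO (1 atm), MeCN, 25 °C
Reagents that add atoms: carbon monoxide, [C-]#[O+]; lithium bromide, [Li+].[Br-]
Why: Proposed new method: hydroxyl-directed anti-bromopalladation/carbonylative lactonisation – divalent palladium held by the tertiary hydroxyl and the alkyne is attacked by external bromide at the proximal alkyne carbon, the metal ends on the distal carbon cis to the carbinol in a five-membered oxapalladacycle, CO insertion and C–O bond formation close the 3-alkyl-4-bromobutenolide and benzoquinone reoxidises zerovalent palladium, so both lactone rings and both vinylic C–Br bonds form with no bond to a stereocentre broken (5S,6S,11R,12R and the side-chain R centre are retained); closest known reaction types are the PdCl2/CuCl2 halocarbonylative cyclisation of propargylic alcohols to α-(haloalkylidene)-β-lactones, trans-halopalladation-initiated cyclisations in LiBr/AcOH and the palladium-catalysed cyclocarbonylation of (Z)-3-halo-allylic alcohols to butenolides.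

**Compound list**
1 | methyl 1-hydroxycyclopropane-1-carboxylate | COC(=O)C1(O)CC1 | starting material
2 | hex-1-yne | CCCCC#C | starting material
3 | hex-1-yn-1-ylmagnesium chloride | CCCCC#C[Mg]Cl | intermediate
4 | 1-hydroxy-N-methoxy-N-methylcyclopropane-1-carboxamide (Weinreb amide, present in the flask as its chloromagnesium alkoxide) | CON(C)C(=O)C1(O)CC1 | intermediate
5 | 1-(1-hydroxycyclopropyl)hept-2-yn-1-one | CCCCC#CC(=O)C1(O)CC1 | intermediate
6 | (2S)-2-(hex-1-yn-1-yl)-2-hydroxycyclobutan-1-one | CCCCC#C[C@@]1(O)CCC1=O | intermediate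
7 | (4S)-4-(hex-1-yn-1-yl)-4-hydroxycyclobut-2-en-1-one | CCCCC#C[C@@]1(O)C=CC1=O | intermediate
8 | (3R)-hex-1-yn-3-ol | C#C[C@@H](CCC)O | starting material
9 | bromomagnesium (3R)-1-(bromomagnesio)hex-1-yn-3-olate | Br[Mg]C#C[C@@H](CCC)O[Mg]Br | intermediate
10 | (1S,2S)-1-(hex-1-yn-1-yl)-2-[(3R)-3-hydroxyhex-1-yn-1-yl]cyclobut-3-ene-1,2-diol (present in the flask as its tris(bromomagnesium) alkoxide) | CCCCC#C[C@@]1(O)C=C[C@]1(O)C#C[C@@H](CCC)O | intermediate
11 | (3S,4S)-3-(hex-1-yn-1-yl)-3,4-bis(trimethylsilyloxy)-4-[(3R)-3-(trimethylsilyloxy)hex-1-yn-1-yl]cyclobut-1-ene | CCCCC#C[C@@]1(O[Si](C)(C)C)C=C[C@]1(O[Si](C)(C)C)C#C[C@@H](CCC)O[Si](C)(C)C | intermediate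
12 | (1S,2S,3R,4R)-3,4-dibromo-1-(hex-1-yn-1-yl)-1,2-bis(trimethylsilyloxy)-2-[(3R)-3-(trimethylsilyloxy)hex-1-yn-1-yl]cyclobutane | CCCCC#C[C@@]1(O[Si](C)(C)C)[C@@H](Br)[C@H](Br)[C@]1(O[Si](C)(C)C)C#C[C@@H](CCC)O[Si](C)(C)C | intermediate
13 | (1S,2S,3R,4R)-3,4-dibromo-1-(hex-1-yn-1-yl)-2-[(3R)-3-hydroxyhex-1-yn-1-yl]cyclobutane-1,2-diol | CCCCC#C[C@@]1(O)[C@@H](Br)[C@H](Br)[C@]1(O)C#C[C@@H](CCC)O | intermediate
14 | (3R)-1-[(1S,2S,3R,4R)-3,4-dibromo-2-(hex-1-yn-1-yl)-1,2-dihydroxycyclobutyl]hex-1-yn-3-yl acetate | CCCCC#C[C@@]1(O)[C@@H](Br)[C@H](Br)[C@]1(O)C#C[C@@H](CCC)OC(C)=O | intermediate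
15 | (1R)-1-[(5S,6S,11R,12R)-4,10,11,12-tetrabromo-3-butyl-2,8-dioxo-1,7-dioxadispiro[4.0.4.2]dodeca-3,9-dien-9-yl]butyl acetate (the two lactone oxygens trans on the cyclobutane, each ring bromine anti to its vicinal lactone oxygen and trans to the other ring bromine) | CCCCC1=C(Br)[C@@]2(OC1=O)[C@@H](Br)[C@H](Br)[C@@]21OC(=O)C([C@@H](CCC)OC(C)=O)=C1Br | target

**Step count and risks**
Total step count: 7. Longest linear sequence: 7 steps (1 to 15; compounds 2 and 8 are bought).

The three steps most likely to fail:

Risk at step 2 (new asymmetric ring expansion). The enantioselectivity may be low. The hydroxy ynone 5 can also close to a spiro-3(2H)-furanone by oxa-Michael addition, or the cyclopropanol can open. Fallback with known chemistry: set out from 5 and run the α-ketol ring expansion without chiral control (Yb(OTf)3, CH2Cl2, 25 °C, or heat in toluene). This gives the racemic ketol. The enantiomers are then separated by preparative chromatography on a chiral stationary phase. The wanted enantiomer is 6, where the route is rejoined. The unwanted one, (2R)-2-(hex-1-yn-1-yl)-2-hydroxycyclobutan-1-one F1, is set aside.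

Risk at step 3 (dehydrogenation of a cyclobutanone). Cyclobutanone enolisation is slow and the cyclobutenone 7 is a reactive Michael acceptor, so direct IBX dehydrogenation may stall or over-react. Fallback by α-functionalisation and elimination: set out from 6. Acid-type α-selenenylation through the enol (PhSeCl, EtOAc, 25 °C) gives (2S)-2-(hex-1-yn-1-yl)-2-hydroxy-4-(phenylselanyl)cyclobutan-1-one F2 as both C4 epimers. Oxidation (H2O2, pyridine, CH2Cl2, 0 °C) and selenoxide syn-elimination then give 7, where the route is rejoined.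

Risk at step 7 (new bromocarbonylative double lactonisation). Bromide may attack the distal alkyne carbon, which would lead to β-lactones. The vinylpalladium may be protonated before CO insertion. The propargylic acetate may also take part. Fallback with known chemistry: set out from 14. Br2 (2.1 equiv, CH2Cl2, 0 °C) adds anti to both alkynes and gives (1E,3R)-1,2-dibromo-1-[(1S,2S,3R,4R)-3,4-dibromo-2-[(1E)-1,2-dibromohex-1-en-1-yl]-1,2-dihydroxycyclobutyl]hex-1-en-3-yl acetate F3. In F3 the distal vinylic bromine is cis to each tertiary hydroxyl. Cyclocarbonylation with Pd(PPh3)4 (zerovalent palladium), CO (1 atm) and i-Pr2NEt in MeCN at 50 °C then inserts into that C–Br bond, takes up CO and lactonises. This is the known butenolide synthesis from (Z)-3-halo-allylic alcohols and gives 15 directly. The fallback has its own risk: zerovalent palladium may also attack the ring dibromide.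

Two further weak points have no fallback here. In step 4 the trans-selectivity rests on the chelate model. In step 5 the preference for bromine anti to oxygen is argued from sterics and dipoles, not from a precedent on this ring.

**Further compounds**
F1 | step 2 | (2R)-2-(hex-1-yn-1-yl)-2-hydroxycyclobutan-1-one | CCCCC#C[C@]1(O)CCC1=O
F2 | step 3 | (2S)-2-(hex-1-yn-1-yl)-2-hydroxy-4-(phenylselanyl)cyclobutan-1-one (C4 epimers) | CCCCC#C[C@@]1(O)CC([Se]c2ccccc2)C1=O
F3 | step 7 | (1E,3R)-1,2-dibromo-1-[(1S,2S,3R,4R)-3,4-dibromo-2-[(1E)-1,2-dibromohex-1-en-1-yl]-1,2-dihydroxycyclobutyl]hex-1-en-3-yl acetate | CCCC/C(Br)=C(\Br)[C@@]1(O)[C@@H](Br)[C@H](Br)[C@]1(O)/C(Br)=C(Br)/[C@@H](CCC)OC(C)=O
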